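## The problem

Ring positions are numbered C1 (carbinol) to C6, the chain on C2 is C7–C10, and the linker carbons are Ca (on C4) and Cb. Target 22 is a C2-symmetric C30 compound in which two identical cyclohexenol rings are joined through C4 and C4' by an (E,E)-buta-1,3-diene, so that the ring olefins C3=C4 and the linker form one conjugated tetraene. Only one half has to be built, provided the last carbon–carbon bond is made at the centre of the linker with full control of olefin geometry. Each ring carries the carbinol C1 (R) beside the all-carbon quaternary C2 (S), with the C7–C10 chain cis and the methyl trans to the hydroxyl; C2 is the hard centre and C1 is the only neighbour that can control it. The epoxide carbon C9 (R) lies three bonds from C2 on a flexible chain and can be set only by a chiral reagent. The trisubstituted epoxides are acid-labile, the C1 oxygen is placed to open its own epoxide at C9 in a six-membered closure, and the tetraene tolerates neither acid nor electrophilic oxidants. The epoxide must therefore be made late but before the polyene exists, and the end game must stay neutral or mildly basic. The enabling feature is that in each ring C3 is olefinic and C7 sits on C2 on the hydroxyl face, so C7 can be regarded as having once been bonded to C3 as well, as the apex of a cyclopropane (C2, C3, C7) cis to the C1 hydroxyl; a hydroxyl-directed carbenoid can build that ring on a C2=C3 olefin, and a C4 carbonyl can later cut it at C3–C7, leaving C7 as CH2 and C3=C4 as an enolate.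

## Retrosynthesis

**22 ⇒ 21 ⇒ 2 × 20 (central Cb–Cb' bond).** Removing the two silyl ethers of 21 is the last operation. The linker is cut at its centre. Cutting both C4–Ca bonds instead would need a four-carbon (E,E)-dienyl bis-metal partner that is not a catalogue compound. Cutting the Ca=Cb olefins would replace a stereospecific coupling by two olefinations whose geometry has to be won each time. The central cut gives two identical (E)-dienylboronates 20, half the size of the target. The forward reaction must be an oxidative homocoupling that retains olefin geometry and spares epoxide and silyl ether.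

**20 ⇒ 19 ⇒ 16 + 17 (B–Cb and C4–Ca).** The boronate is traced to terminal enyne 19 by syn hydroboration, which creates the E olefin. The C4–Ca bond is cut by a Sonogashira disconnection to enol triflate 16 and ethynyltrimethylsilane 17. The alkyne brings both linker carbons of one half as a cheap reagent. The problem is reduced to a regiodefined enol triflate, that is, to a C3=C4 enolate of a C4 ketone.

**16 ⇒ 15 (epoxide oxygen).** The epoxide is removed to the C9=C10 olefin of 15. This is the one point where it can be introduced cleanly. The only other olefin in 15 is the electron-poor enol triflate, no polyene is present yet, and the strongly reducing step lies behind. The forward step must be reagent-controlled for the (R) configuration, since C9 is remote.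

**15 ⇒ 14 ⇒ 13 (reconnect C3–C7).** A C4 ketone with a quaternary C2 would be deprotonated at C5, not at the hindered C3, so the C3=C4 enolate 14 cannot come from deprotonation. It is generated regiospecifically by reconnecting C3 to C7: reductive cleavage of cyclopropyl ketone 13 cuts the C3–C7 bond, which overlaps with the carbonyl π system, and delivers 14. This step also converts C7 into the CH2 group of the chain. The forward reaction must cleave the exocyclic and not the ring cyclopropane bond and leave the isolated olefin and the silyl ether intact.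

**13 ⇒ 12 ⇒ 11 (functional group changes).** The ketone of 13 is masked as the dimethyl ketal of 12, and the silyl ether is traced to the free hydroxyl of 11. The ketal is needed because the carbenoid step requires a nucleophilic olefin and an enone would not serve. The free hydroxyl is the directing group of that step.

**11 ⇒ 8 + 4 (C2–C7 and C3–C7).** Both cyclopropane bonds are cut at once, giving allylic alcohol 8 and gem-diiodide 4 as carbenoid precursor. Compared with alkylating a C1 ketone enolate at C2, this cut brings the whole chain in one step. It forms the quaternary centre by a suprafacial delivery tied to the C1 oxygen, so the cis relation of chain and hydroxyl cannot come out wrong. The precursor 8 has one stereocentre and nine carbons. The forward reaction must transfer a substituted carbenoid to a trisubstituted olefin without harming the allylic ketal.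

**8 ⇒ 7 ⇒ 6 ⇒ 5 and 4 ⇒ 1 + 2.** The single stereocentre of 8 comes from enantioselective reduction of enone 7. Enone 7 is the partly hydrogenated form of quinone monoketal 6, obtained by oxidative dearomatisation of phenol 5. Diiodide 4 is the alkylation product of metallated diiodomethane 1 with prenyl bromide 2.

## Roads not taken

Alternative 1: The linker is cut at both Ca–Cb bonds. In the forward step the bis(bromomagnesium) acetylide A2 adds to two molecules of ring enal A1 to give the C30 but-2-yne-1,4-diol A3.
- Merits: the step is bidirectional, needs no noble metal, and the carbinol configuration is irrelevant.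
- Weak points: the step builds only the linker, so the ring stereocentres of A1 must be supplied by other chemistry. A3 must then lose both hydroxyls in a reductive 1,4-elimination through doubly allylic intermediates, where diene geometry and cumulene formation are not secured. The epoxide cannot survive these steps, so A1 carries an acetonide and both epoxides have to be made on the finished tetraene.
- Comparison: the coupling itself is cheaper and more scalable than a homocoupling catalysed by Pd(OAc)2. The chosen plan offers in return a linker geometry fixed by syn hydroboration and a stereoretentive coupling, and a key step that also creates the quaternary centre.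

Alternative 2: The ring is cut at C1–C2 and C5–C6. Silyloxydiene A4 and but-3-en-2-one A5 combine in a Diels–Alder reaction under a chiral oxazaborolidinium Lewis acid to give cycloadduct A6, with the acetyl group cis to the chain.
- Merits: ring, quaternary centre and C1 are made in one catalytic step from acyclic material, and the silyl enol ether of A6 is already the C4 handle.
- Weak points: the reacting terminus of A4 is fully substituted, and its methyl group occupies the inside position of the s-cis diene. This retards cycloaddition and puts endo and enantiofacial control at the limit of what such catalysts are known to do. The acetyl group of A6 must become the hydroxyl by Baeyer–Villiger oxidation, in a molecule whose enol ether and trisubstituted olefin are more reactive toward a peracid than the ketone.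
- Comparison: if the cycloaddition performed, this road would reach the stage of 15 in fewer steps and with catalytic control of both ring centres at once, which the chosen plan cannot match. The chosen plan offers in return a relative configuration fixed by intramolecular delivery, and it never exposes the chain olefin to an oxidant before the planned epoxidation.

Alternative 3: The ring is cut at C2–C3. Indium tribromide A8 activates cis-epoxide A7, the terminal alkyne carbon attacks the tertiary epoxide carbon with inversion, and bromide from A8 captures the vinyl cation to give bromocyclohexenol A9.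
- Merits: A9 is the free alcohol with a halide at C4 and the correct (1R,2S) configuration. Its absolute configuration would come from a reliable allylic-alcohol epoxidation, and no protecting group is needed.
- Weak points: a terminal alkyne is a weak nucleophile for a tertiary epoxide carbon. Ionisation to the tertiary cation (loss of configuration at C2), hydride or alkyl shift to carbonyl compounds, and direct bromide opening by A8 all compete. The chain olefin of A7 is a better π-nucleophile than the alkyne and can reach the other epoxide carbon in a five-membered closure. A7 also needs a three-carbon extension next to an epoxide.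
- Comparison: this road would be the shortest of all if the cyclisation were clean. The chosen plan offers in return a concerted, non-cationic construction of C2 and a cleavage step with a well-understood stereoelectronic preference.

Key step: step 5

Assumption: C7 of 11, 12 and 13 is drawn as the exo epimer; the endo epimer would serve equally, because C7 becomes CH2 in step 8.

## Route

Step 1
Reactants: 1 diiodomethane; 2 1-bromo-3-methylbut-2-ene
Product: 4 5,5-diiodo-2-methylpent-2-ene, via diiodomethyllithium 3 (not isolated)
Conditions: LiN(SiMe3)2, THF/Et2O, −78 °C; then 2, −78 °C → rt, dark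
Reagents that add atoms: none
Why: Deprotonation of diiodomethane gives diiodomethyllithium, stable at −78 °C, which is alkylated by the allylic bromide in an SN2 reaction at the primary carbon (alkylation of a metallated gem-dihalide).

Step 2
Reactants: 5 4-methoxy-2-methylphenol
Product: 6 4,4-dimethoxy-2-methylcyclohexa-2,5-dien-1-one
Conditions: PhI(OAc)2, MeOH, 0 °C; NaHCO3 work-up
Reagents that add atoms: methanol, CO
Why: Oxidative dearomatisation of a para-alkoxyphenol by trivalent iodine: the aryloxyiodane loses iodobenzene and methanol adds at the methoxy-bearing para carbon to give the quinone monoketal.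

Step 3
Reactants: 6 4,4-dimethoxy-2-methylcyclohexa-2,5-dien-1-one
Product: 7 4,4-dimethoxy-2-methylcyclohex-2-en-1-one
Conditions: H2 (1 atm), RhCl(PPh3)3 (5 mol %), toluene, rt
Reagents that add atoms: none
Why: Homogeneous hydrogenation with RhCl(PPh3)3 discriminates by olefin substitution, so the disubstituted C5=C6 bond of the cross-conjugated dienone should be reduced and the methyl-bearing trisubstituted C2=C3 bond kept; the neutral medium spares the ketal.

Step 4
Reactants: 7 4,4-dimethoxy-2-methylcyclohex-2-en-1-one
Product: 8 (1R)-4,4-dimethoxy-2-methylcyclohex-2-en-1-ol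
Conditions: (S)-Me-CBS oxazaborolidine (10 mol %), BH3·SMe2, THF, −20 °C; MeOH quench, aq. NaHCO3
Reagents that add atoms: none
Why: CBS reduction of an α-substituted cyclic enone: the ketone binds the catalyst boron with the methyl-bearing vinyl arm as the large group and the coordinated borane delivers hydride to the face that gives the (R) alcohol; the work-up is kept non-acidic because 8 can lose methanol and water to an arene.

Step 5
Reactants: 8 (1R)-4,4-dimethoxy-2-methylcyclohex-2-en-1-ol; 4 5,5-diiodo-2-methylpent-2-ene
Product: 11 (1S,2R,6R,7R)-5,5-dimethoxy-1-methyl-7-(3-methylbut-2-en-1-yl)bicyclo[4.1.0]heptan-2-ol, via ethylzinc alkoxide 9 (not isolated), via iodoalkylzinc alkoxide 10 (not isolated)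
Conditions: Et2Zn (1.1 equiv), CH2Cl2, 0 °C; then Et2Zn (2 equiv), 4 (4 equiv), −40 → 0 °C; pyridine, aq. NaHCO3
Reagents that add atoms: none
Why: Et2Zn converts 8 into ethylzinc alkoxide 9, and iodine–zinc exchange with gem-diiodide 4 places the α-iodoalkyl group on the alkoxide-bound zinc (10), so that C7 is held over the hydroxyl face of the C2=C3 olefin. Transfer follows the butterfly-type transition state of the Simmons–Smith cyclopropanation in its Furukawa form: the C2–C7 and C3–C7 bonds form together while iodide passes to zinc, so the three-membered ring closes by a concerted, stereospecific [2+1] addition and not by a stepwise ring closure. The closest known reaction type is the hydroxyl-directed cyclopropanation of cyclohex-2-en-1-ols with zinc carbenoids, including alkyl-substituted carbenoids generated from 1,1-diiodoalkanes and Et2Zn. C2 and C3 are controlled by the C1 stereocentre through the zinc alkoxide tether, which puts the cyclopropane cis to oxygen and forces the C2 methyl trans. C7 should take the exo configuration for steric reasons, but this centre is of no consequence because it becomes CH2 in step 8. The step needs facial selectivity, secured by the tether, and chemoselectivity for the ring olefin over the prenyl olefins of 4 and 11, secured by the rate advantage of alkoxide-directed over undirected transfer. Pre-forming 9, keeping Et2Zn in excess so that the zinc halide formed remains EtZnI, and a basic quench protect the acid-labile allylic ketal, and the excess of 4 makes up for carbenoid lost by 1,2-hydride shift.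

Step 6
Reactants: 11 (1S,2R,6R,7R)-5,5-dimethoxy-1-methyl-7-(3-methylbut-2-en-1-yl)bicyclo[4.1.0]heptan-2-ol
Product: 12 tert-butyl{[(1S,2R,6R,7R)-5,5-dimethoxy-1-methyl-7-(3-methylbut-2-en-1-yl)bicyclo[4.1.0]heptan-2-yl]oxy}dimethylsilane
Conditions: TBSCl, imidazole, DMAP (cat.), DMF, 45 °C
Reagents that add atoms: tert-butyldimethylsilyl chloride, CC(C)(C)[Si](C)(C)Cl
Why: Imidazole-promoted silylation of a secondary alcohol under non-acidic conditions that leave the ketal untouched; the ether is needed because a free hydroxyl would protonate the enolate and be triflated in step 8.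

Step 7
Reactants: 12 tert-butyl{[(1S,2R,6R,7R)-5,5-dimethoxy-1-methyl-7-(3-methylbut-2-en-1-yl)bicyclo[4.1.0]heptan-2-yl]oxy}dimethylsilane
Product: 13 (1R,5R,6S,7R)-5-[(tert-butyldimethylsilyl)oxy]-6-methyl-7-(3-methylbut-2-en-1-yl)bicyclo[4.1.0]heptan-2-one
Conditions: PPTS (cat.), acetone/H2O, rt
Reagents that add atoms: water, O
Why: Mild acid hydrolysis of a dimethyl ketal, helped by the cyclopropyl-stabilised oxocarbenium ion; the hindered silyl ether and the trisubstituted olefin are stable to pyridinium tosylate.

Step 8
Reactants: 13 (1R,5R,6S,7R)-5-[(tert-butyldimethylsilyl)oxy]-6-methyl-7-(3-methylbut-2-en-1-yl)bicyclo[4.1.0]heptan-2-one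
Product: 15 (3S,4R)-4-[(tert-butyldimethylsilyl)oxy]-3-methyl-3-(4-methylpent-3-en-1-yl)cyclohex-1-en-1-yl trifluoromethanesulfonate, via lithium enolate 14 (not isolated)
Conditions: Li, NH3(l)/THF, t-BuOH (1 equiv), −78 °C; isoprene; NH3 removed; PhNTf2, THF, −78 → 0 °C
Reagents that add atoms: N-phenylbis(trifluoromethanesulfonimide), O=S(=O)(N(c1ccccc1)S(=O)(=O)C(F)(F)F)C(F)(F)F
Why: Dissolving-metal cleavage of a cyclopropyl ketone: the ketyl opens the exocyclic C3–C7 bond, which overlaps with the carbonyl π system and gives the less substituted carbanion, the C7 anion is protonated to CH2, and the C3=C4 lithium enolate 14 is captured on oxygen by the triflimide (reductive enolate trapping). The stereocentres C1 and C2 are not touched, and isolated olefins and silyl ethers are inert to Li/NH3.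

Step 9
Reactants: 15 (3S,4R)-4-[(tert-butyldimethylsilyl)oxy]-3-methyl-3-(4-methylpent-3-en-1-yl)cyclohex-1-en-1-yl trifluoromethanesulfonate
Product: 16 (3S,4R)-4-[(tert-butyldimethylsilyl)oxy]-3-{2-[(2R)-3,3-dimethyloxiran-2-yl]ethyl}-3-methylcyclohex-1-en-1-yl trifluoromethanesulfonate
Conditions: D-fructose-derived Shi ketone (30 mol %), KHSO5, K2CO3, Bu4NHSO4, MeCN/CH2(OMe)2/aq. Na2B4O7 buffer (pH 10.5), 0 °C
Reagents that add atoms: potassium peroxymonosulfate, [K+].[O-]S(=O)(=O)OO
Why: Shi epoxidation: the chiral dioxirane transfers oxygen through a spiro transition state to the electron-rich trisubstituted olefin, and the D-fructose-derived ketone should give the (R) epoxide as it does for other 2-methylalk-2-enes, by reagent control. The enol triflate olefin is too electron-poor to react, and the basic buffer protects the epoxide; any C9 epimer is best removed here, before dimerisation.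

Step 10
Reactants: 16 (3S,4R)-4-[(tert-butyldimethylsilyl)oxy]-3-{2-[(2R)-3,3-dimethyloxiran-2-yl]ethyl}-3-methylcyclohex-1-en-1-yl trifluoromethanesulfonate; 17 ethynyltrimethylsilane
Product: 19 tert-butyl{[(1R,2S)-2-{2-[(2R)-3,3-dimethyloxiran-2-yl]ethyl}-4-ethynyl-2-methylcyclohex-3-en-1-yl]oxy}dimethylsilane, via trimethylsilyl enyne 18 (not isolated)
Conditions: 17, Pd(PPh3)4 (5 mol %), CuI (10 mol %), i-Pr2NH, THF, rt; then K2CO3, MeOH, rt, under argon
Reagents that add atoms: none
Why: Sonogashira coupling of an alkenyl triflate (oxidative addition to zerovalent palladium, transmetalation from the copper acetylide, reductive elimination), followed in the same flask by methoxide-induced protodesilylation of the alkynylsilane; epoxide and silyl ether are stable to amine and carbonate.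

Step 11
Reactants: 19 tert-butyl{[(1R,2S)-2-{2-[(2R)-3,3-dimethyloxiran-2-yl]ethyl}-4-ethynyl-2-methylcyclohex-3-en-1-yl]oxy}dimethylsilane
Product: 20 tert-butyl{[(1R,2S)-2-{2-[(2R)-3,3-dimethyloxiran-2-yl]ethyl}-2-methyl-4-[(E)-2-(4,4,5,5-tetramethyl-1,3,2-dioxaborolan-2-yl)ethenyl]cyclohex-3-en-1-yl]oxy}dimethylsilane
Conditions: HBpin, Cp2Zr(H)Cl (10 mol %), Et3N (10 mol %), CH2Cl2, rt
Reagents that add atoms: pinacolborane, [H]B1OC(C)(C)C(C)(C)O1
Why: Zirconium-catalysed hydroboration of a terminal alkyne: syn addition with boron at the terminal carbon gives only the (E)-alkenylboronate, and the trisubstituted ring olefin and the epoxide should not react with pinacolborane at room temperature.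

Step 12
Reactants: 20 tert-butyl{[(1R,2S)-2-{2-[(2R)-3,3-dimethyloxiran-2-yl]ethyl}-2-methyl-4-[(E)-2-(4,4,5,5-tetramethyl-1,3,2-dioxaborolan-2-yl)ethenyl]cyclohex-3-en-1-yl]oxy}dimethylsilane (two molecules)
Product: 21 (1E,3E)-1,4-bis[(3S,4R)-4-[(tert-butyldimethylsilyl)oxy]-3-{2-[(2R)-3,3-dimethyloxiran-2-yl]ethyl}-3-methylcyclohex-1-en-1-yl]buta-1,3-diene
Conditions: Pd(OAc)2 (10 mol %), K2CO3, THF/MeOH/H2O, O2 (1 atm), rt, dark
Reagents that add atoms: none
Why: Oxidative homocoupling of an alkenylboronate: two base-assisted transmetalations to divalent palladium and reductive elimination form the central Cb–Cb' bond with retention at both olefins, and O2 returns zerovalent palladium to the divalent state; the aqueous carbonate medium does not affect epoxides or silyl ethers.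

Step 13
Reactants: 21 (1E,3E)-1,4-bis[(3S,4R)-4-[(tert-butyldimethylsilyl)oxy]-3-{2-[(2R)-3,3-dimethyloxiran-2-yl]ethyl}-3-methylcyclohex-1-en-1-yl]buta-1,3-diene
Product: 22 (1R,1'R,2S,2'S)-4,4'-[(1E,3E)-buta-1,3-diene-1,4-diyl]bis(2-{2-[(2R)-3,3-dimethyloxiran-2-yl]ethyl}-2-methylcyclohex-3-en-1-ol)
Conditions: Bu4NF, AcOH, THF, 0 °C → rt, dark
Reagents that add atoms: none
Why: Fluoride cleavage of the two silyl ethers; buffering with acetic acid keeps the liberated oxygen protonated so that it should not attack the neighbouring epoxide, and no acid strong enough to open the epoxides or isomerise the tetraene is present.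

## Compound list

1 | diiodomethane | ICI | starting material
2 | 1-bromo-3-methylbut-2-ene | CC(C)=CCBr | starting material
3 | diiodomethyllithium | [Li]C(I)I | intermediate
4 | 5,5-diiodo-2-methylpent-2-ene | CC(C)=CCC(I)I | intermediate
5 | 4-methoxy-2-methylphenol | COc1ccc(O)c(C)c1 | starting material
6 | 4,4-dimethoxy-2-methylcyclohexa-2,5-dien-1-one | COC1(OC)C=CC(=O)C(C)=C1 | intermediate
7 | 4,4-dimethoxy-2-methylcyclohex-2-en-1-one | CC1=CC(OC)(OC)CCC1=O | intermediate
8 | (1R)-4,4-dimethoxy-2-methylcyclohex-2-en-1-ol | CC1=CC(OC)(OC)CC[C@H]1O | intermediate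
9 | ethyl{[(1R)-4,4-dimethoxy-2-methylcyclohex-2-en-1-yl]oxy}zinc | CC[Zn]O[C@@H]1CCC(OC)(OC)C=C1C | intermediate
10 | {[(1R)-4,4-dimethoxy-2-methylcyclohex-2-en-1-yl]oxy}(1-iodo-4-methylpent-3-en-1-yl)zinc | CC(C)=CCC(I)[Zn]O[C@@H]1CCC(OC)(OC)C=C1C | intermediate
11 | (1S,2R,6R,7R)-5,5-dimethoxy-1-methyl-7-(3-methylbut-2-en-1-yl)bicyclo[4.1.0]heptan-2-ol (cyclopropane cis to hydroxyl, chain exo) | O[C@@H]1CCC(OC)(OC)[C@@H]2[C@@H](CC=C(C)C)[C@]12C | intermediate
12 | tert-butyl{[(1S,2R,6R,7R)-5,5-dimethoxy-1-methyl-7-(3-methylbut-2-en-1-yl)bicyclo[4.1.0]heptan-2-yl]oxy}dimethylsilane | CC(C)(C)[Si](C)(C)O[C@@H]1CCC(OC)(OC)[C@@H]2[C@@H](CC=C(C)C)[C@]12C | intermediate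
13 | (1R,5R,6S,7R)-5-[(tert-butyldimethylsilyl)oxy]-6-methyl-7-(3-methylbut-2-en-1-yl)bicyclo[4.1.0]heptan-2-one | CC(C)(C)[Si](C)(C)O[C@@H]1CCC(=O)[C@@H]2[C@@H](CC=C(C)C)[C@]12C | intermediate
14 | lithium (3S,4R)-4-[(tert-butyldimethylsilyl)oxy]-3-methyl-3-(4-methylpent-3-en-1-yl)cyclohex-1-en-1-olate | [Li+].CC(C)(C)[Si](C)(C)O[C@@H]1CCC([O-])=C[C@]1(C)CCC=C(C)C | intermediate
15 | (3S,4R)-4-[(tert-butyldimethylsilyl)oxy]-3-methyl-3-(4-methylpent-3-en-1-yl)cyclohex-1-en-1-yl trifluoromethanesulfonate | CC(C)(C)[Si](C)(C)O[C@@H]1CCC(OS(=O)(=O)C(F)(F)F)=C[C@]1(C)CCC=C(C)C | intermediate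
16 | (3S,4R)-4-[(tert-butyldimethylsilyl)oxy]-3-{2-[(2R)-3,3-dimethyloxiran-2-yl]ethyl}-3-methylcyclohex-1-en-1-yl trifluoromethanesulfonate | CC(C)(C)[Si](C)(C)O[C@@H]1CCC(OS(=O)(=O)C(F)(F)F)=C[C@]1(C)CC[C@H]2OC2(C)C | intermediate
17 | ethynyltrimethylsilane | C#C[Si](C)(C)C | starting material
18 | tert-butyl{[(1R,2S)-2-{2-[(2R)-3,3-dimethyloxiran-2-yl]ethyl}-2-methyl-4-[(trimethylsilyl)ethynyl]cyclohex-3-en-1-yl]oxy}dimethylsilane | CC(C)(C)[Si](C)(C)O[C@@H]1CCC(C#C[Si](C)(C)C)=C[C@]1(C)CC[C@H]2OC2(C)C | intermediate
19 | tert-butyl{[(1R,2S)-2-{2-[(2R)-3,3-dimethyloxiran-2-yl]ethyl}-4-ethynyl-2-methylcyclohex-3-en-1-yl]oxy}dimethylsilane | CC(C)(C)[Si](C)(C)O[C@@H]1CCC(C#C)=C[C@]1(C)CC[C@H]2OC2(C)C | intermediate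
20 | tert-butyl{[(1R,2S)-2-{2-[(2R)-3,3-dimethyloxiran-2-yl]ethyl}-2-methyl-4-[(E)-2-(4,4,5,5-tetramethyl-1,3,2-dioxaborolan-2-yl)ethenyl]cyclohex-3-en-1-yl]oxy}dimethylsilane | CC(C)(C)[Si](C)(C)O[C@@H]1CCC(/C=C/B2OC(C)(C)C(C)(C)O2)=C[C@]1(C)CC[C@H]3OC3(C)C | intermediate
21 | (1E,3E)-1,4-bis[(3S,4R)-4-[(tert-butyldimethylsilyl)oxy]-3-{2-[(2R)-3,3-dimethyloxiran-2-yl]ethyl}-3-methylcyclohex-1-en-1-yl]buta-1,3-diene | CC(C)(C)[Si](C)(C)O[C@@H]1CCC(/C=C/C=C/C2=C[C@](C)(CC[C@H]3OC3(C)C)[C@H](O[Si](C)(C)C(C)(C)C)CC2)=C[C@]1(C)CC[C@H]4OC4(C)C | intermediate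
22 | (1R,1'R,2S,2'S)-4,4'-[(1E,3E)-buta-1,3-diene-1,4-diyl]bis(2-{2-[(2R)-3,3-dimethyloxiran-2-yl]ethyl}-2-methylcyclohex-3-en-1-ol) | CC1(C)O[C@@H]1CC[C@@]1(C)C=C(/C=C/C=C/C2=C[C@](C)(CC[C@H]3OC3(C)C)[C@H](O)CC2)CC[C@H]1O | target

## Step count and risks

Total step count: 13. Longest linear sequence: 12 steps (5 to 22, steps 2–13); step 1 is a one-step branch that supplies 4.

**Step 5 (key step).**
- Most likely failure: carbenoid transfer to the trisubstituted olefin, which is hindered and inductively deactivated by the neighbouring ketal, is too slow. The α-iodoalkylzinc species then decomposes by 1,2-hydride shift or adds undirected to a prenyl olefin. Ionisation of the allylic ketal by zinc halide, followed by aromatisation, is the second hazard.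
- Fallback: C7 is delivered first without its chain, and the chain is attached afterwards. Setting out from 8, the zinc carbenoid made from iodoform and Et2Zn (no β-hydrogen, no olefin) should give, again under alkoxide direction, the iodocyclopropanol F1. Silylation (TBSCl, imidazole, DMF) gives the silyl ether F2. Iodine–lithium exchange (t-BuLi, Et2O, −78 °C) gives the configurationally stable cyclopropyllithium F3. Alkylation of F3 with 2 at the primary carbon returns to the route at 12 (or its C7 epimer, equally serviceable).

**Step 12.**
- Most likely failure: under O2 the carbon–boron bond is oxidised or protonated faster than the second transmetalation occurs, or the tetraene formed is degraded by oxygen and light.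
- Fallback: the symmetric bond is made by cross-coupling under argon. Setting out from 20, half of the material is converted by stereoretentive iododeboronation (NaOH, then I2, THF, 0 °C) into the (E)-dienyl iodide F4. Suzuki–Miyaura coupling of F4 with the remaining 20 (Pd(PPh3)4, aq. K3PO4, THF, rt) returns to the route at 21.

**Step 8.**
- Most likely failure: proton transfer during removal of ammonia, with amide or alkoxide present, returns part of the enolate to the ketone or moves it to C5 before triflation. Over-reduction of the ketone, competing cleavage of the ring bond C2–C3, or rearrangement of the transient homoallyl radical at C7 are less likely.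
- Fallback: the regiochemical information is stored in an isolable compound. Setting out from 13, the same reduction is quenched with Me3SiCl/Et3N to give the trimethylsilyl enol ether F5, which is purified. MeLi (THF, 0 °C) regenerates lithium enolate 14 free of other bases, and PhNTf2 then returns to the route at 15.

**Step 3.**
- Most likely failure: loss of selectivity between the two ring olefins (over-reduction), or loss of methanol from a reduced intermediate with return to an arene.
- Fallback: both olefins are reduced and the required one is reintroduced regioselectively. Setting out from 6, exhaustive hydrogenation (H2, Rh/Al2O3, EtOAc) gives the racemic saturated ketone F6. Equilibrating silylation (Me3SiCl, Et3N, DMF, 80 °C) gives the more substituted trimethylsilyl enol ether F7. Saegusa–Ito oxidation (Pd(OAc)2, MeCN) returns to the route at 7, erasing the stereocentre of F6.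

**Step 13.**
- Most likely failure: slow cleavage of the hindered silyl ethers, during which the liberated C1 alkoxide opens the epoxide at C9 in a six-membered closure, or degradation of the tetraene on prolonged treatment.
- Fallback: the silyl group is removed before the epoxide exists. Setting out from 15, HF·pyridine (THF, 0 °C) gives hydroxy triflate F8, and Shi epoxidation gives epoxy alcohol F9. Sonogashira coupling with 17 gives the trimethylsilyl enyne F10, and K2CO3/MeOH gives the terminal enyne F11. Hydroboration with excess HBpin (the transient O–B bond is cleaved on work-up) gives boronate F12. Oxidative homocoupling of F12 under the conditions of step 12 ends the synthesis directly at 22.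

## Further compounds

F1 | step 5 | (1S,2R,6R)-7-iodo-5,5-dimethoxy-1-methylbicyclo[4.1.0]heptan-2-ol (C7 configuration not defined) | O[C@@H]1CCC(OC)(OC)[C@@H]2C(I)[C@]12C
F2 | step 5 | tert-butyl{[(1S,2R,6R)-7-iodo-5,5-dimethoxy-1-methylbicyclo[4.1.0]heptan-2-yl]oxy}dimethylsilane (C7 configuration not defined) | CC(C)(C)[Si](C)(C)O[C@@H]1CCC(OC)(OC)[C@@H]2C(I)[C@]12C
F3 | step 5 | {5-[(tert-butyldimethylsilyl)oxy]-2,2-dimethoxy-6-methylbicyclo[4.1.0]heptan-7-yl}lithium (ring configuration as in F2) | CC(C)(C)[Si](C)(C)O[C@@H]1CCC(OC)(OC)[C@@H]2C([Li])[C@]12C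
F4 | step 12 | tert-butyl{[(1R,2S)-2-{2-[(2R)-3,3-dimethyloxiran-2-yl]ethyl}-4-[(E)-2-iodoethenyl]-2-methylcyclohex-3-en-1-yl]oxy}dimethylsilane | CC(C)(C)[Si](C)(C)O[C@@H]1CCC(/C=C/I)=C[C@]1(C)CC[C@H]2OC2(C)C
F5 | step 8 | tert-butyldimethyl{[(1R,2S)-2-methyl-2-(4-methylpent-3-en-1-yl)-4-[(trimethylsilyl)oxy]cyclohex-3-en-1-yl]oxy}silane | CC(C)(C)[Si](C)(C)O[C@@H]1CCC(O[Si](C)(C)C)=C[C@]1(C)CCC=C(C)C
F6 | step 3 | 4,4-dimethoxy-2-methylcyclohexan-1-one (racemic) | CC1CC(OC)(OC)CCC1=O
F7 | step 3 | [(4,4-dimethoxy-2-methylcyclohex-1-en-1-yl)oxy]trimethylsilane | CC1=C(O[Si](C)(C)C)CCC(OC)(OC)C1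
F8 | step 13 | (3S,4R)-4-hydroxy-3-methyl-3-(4-methylpent-3-en-1-yl)cyclohex-1-en-1-yl trifluoromethanesulfonate | O[C@@H]1CCC(OS(=O)(=O)C(F)(F)F)=C[C@]1(C)CCC=C(C)C
F9 | step 13 | (3S,4R)-3-{2-[(2R)-3,3-dimethyloxiran-2-yl]ethyl}-4-hydroxy-3-methylcyclohex-1-en-1-yl trifluoromethanesulfonate | O[C@@H]1CCC(OS(=O)(=O)C(F)(F)F)=C[C@]1(C)CC[C@H]2OC2(C)C
F10 | step 13 | (1R,2S)-2-{2-[(2R)-3,3-dimethyloxiran-2-yl]ethyl}-2-methyl-4-[(trimethylsilyl)ethynyl]cyclohex-3-en-1-ol | O[C@@H]1CCC(C#C[Si](C)(C)C)=C[C@]1(C)CC[C@H]2OC2(C)C
F11 | step 13 | (1R,2S)-2-{2-[(2R)-3,3-dimethyloxiran-2-yl]ethyl}-4-ethynyl-2-methylcyclohex-3-en-1-ol | O[C@@H]1CCC(C#C)=C[C@]1(C)CC[C@H]2OC2(C)C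
F12 | step 13 | (1R,2S)-2-{2-[(2R)-3,3-dimethyloxiran-2-yl]ethyl}-2-methyl-4-[(E)-2-(4,4,5,5-tetramethyl-1,3,2-dioxaborolan-2-yl)ethenyl]cyclohex-3-en-1-ol | O[C@@H]1CCC(/C=C/B2OC(C)(C)C(C)(C)O2)=C[C@]1(C)CC[C@H]3OC3(C)C
A1 | alternative 1 | (3S,4R)-4-[(tert-butyldimethylsilyl)oxy]-3-methyl-3-{2-[(4S)-2,2,5,5-tetramethyl-1,3-dioxolan-4-yl]ethyl}cyclohex-1-ene-1-carbaldehyde | O=CC1=C[C@](C)(CC[C@@H]2OC(C)(C)OC2(C)C)[C@H](O[Si](C)(C)C(C)(C)C)CC1
A2 | alternative 1 | ethyne-1,2-diylbis(bromomagnesium) | Br[Mg]C#C[Mg]Br
A3 | alternative 1 | 1,4-bis[(3S,4R)-4-[(tert-butyldimethylsilyl)oxy]-3-methyl-3-{2-[(4S)-2,2,5,5-tetramethyl-1,3-dioxolan-4-yl]ethyl}cyclohex-1-en-1-yl]but-2-yne-1,4-diol (carbinol configuration inconsequential, one epimer drawn) | O[C@@H](C#C[C@H](O)C1=C[C@](C)(CC[C@@H]2OC(C)(C)OC2(C)C)[C@H](O[Si](C)(C)C(C)(C)C)CC1)C1=C[C@](C)(CC[C@@H]2OC(C)(C)OC2(C)C)[C@H](O[Si](C)(C)C(C)(C)C)CC1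
A4 | alternative 2 | (3E)-4,8-dimethyl-2-[(triisopropylsilyl)oxy]nona-1,3,7-triene | C=C(O[Si](C(C)C)(C(C)C)C(C)C)/C=C(\C)CCC=C(C)C
A5 | alternative 2 | but-3-en-2-one | CC(=O)C=C
A6 | alternative 2 | 1-[(1R,2S)-2-methyl-2-(4-methylpent-3-en-1-yl)-4-[(triisopropylsilyl)oxy]cyclohex-3-en-1-yl]ethan-1-one | CC(C)[Si](C(C)C)(C(C)C)OC1=C[C@](C)(CCC=C(C)C)[C@H](C(C)=O)CC1
A7 | alternative 3 | (2S,3R)-3-(but-3-yn-1-yl)-2-methyl-2-(4-methylpent-3-en-1-yl)oxirane | C#CCC[C@H]1O[C@@]1(C)CCC=C(C)C
A8 | alternative 3 | indium tribromide | [In+3].[Br-].[Br-].[Br-]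
A9 | alternative 3 | (1R,2S)-4-bromo-2-methyl-2-(4-methylpent-3-en-1-yl)cyclohex-3-en-1-ol | BrC1=C[C@](C)(CCC=C(C)C)[C@H](O)CC1
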